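**Retrosynthetic overview** (positions numbered as in cyclodeca[b]furan: O1, C2(=O), C3(=CH2), C3a, C4(O-acyl), C5, C6(CO2Me)=C7, C8, C9, C10(CH2OH), C11, C11a)
1. Target 33 ⇐ silyl ether 32 ⇐ ten-membered alcohol 30; the (R)-2-methylbutanoate is put on by a Mitsunobu esterification that inverts C4.
2. Key disconnection is the ring bond C3a–C4: 30 arises from open-chain bromo aldehyde 27 by an intramolecular chromium (Nozaki–Hiyama–Kishi) allylation, in which a 5-substituted 3-(bromomethyl)furan-2(5H)-one attacks its own aldehyde.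
3. Enabling feature: the lactone α-carbon C3 carries the exocyclic CH2 and is bonded to the ring-fusion carbon C3a, which is bonded to the oxygenated C4 of the ten-membered ring. CH2=C3–C3a–C4–O is a homoallylic alcohol, the retron of an allylmetal addition with allyl transposition; the C6=C7 enoate, whose ring bonds are cis, pre-folds the chain.
4. 27 ⇐ Wittig olefination (E-enoate, C6=C7) of an aldehyde carrying the butenolide; the butenolide ⇐ palladium-catalysed carbonylative lactonisation of a (Z)-γ-hydroxy vinyl iodide. C11a comes from a Noyori transfer hydrogenation of an ynone, C10 from an Evans alkylation.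
5. Ring order: five-membered lactone first (step 8), ten-membered carbocycle last (step 15).

Key step: step 15

Remark: hex-5-enoyl chloride, ylide 19 and (R)-2-methylbutanoic acid are taken as purchasable; the acyl side chain is (R), as the given structure specifies.

**Step 1**
Reactants: 1 (4S)-4-benzyl-1,3-oxazolidin-2-one; 2 hex-5-enoyl chloride
Product: 3 (4S)-4-benzyl-3-(hex-5-enoyl)-1,3-oxazolidin-2-one
Conditions: Et3N, DMAP (cat.), CH2Cl2, 0 °C → rt
Reagents that add atoms: none
Why: DMAP-catalysed N-acylation of the oxazolidinone by an acid chloride is the standard loading of an Evans auxiliary and creates no stereocentre.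

**Step 2**
Reactants: 3 (4S)-4-benzyl-3-(hex-5-enoyl)-1,3-oxazolidin-2-one; 4 tert-butyl bromoacetate
Product: 6 tert-butyl (3R)-3-[(4S)-4-benzyl-2-oxo-1,3-oxazolidine-3-carbonyl]hept-6-enoate, via sodium enolate 5 (not isolated)
Conditions: NaN(SiMe3)2, THF, −78 °C; then 4, −78 → −40 °C
Reagents that add atoms: none
Why: Evans asymmetric alkylation, in which the chelated sodium (Z)-enolate is alkylated by the reactive bromoacetate on the face away from the benzyl group, which sets the future C10 centre as R.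

**Step 3**
Reactants: 6 tert-butyl (3R)-3-[(4S)-4-benzyl-2-oxo-1,3-oxazolidine-3-carbonyl]hept-6-enoate
Product: 8 (4R)-4-(but-3-en-1-yl)oxolan-2-one, via hydroxy ester 7 (not isolated)
Conditions: LiBH4, MeOH (1 equiv), Et2O, 0 °C; aqueous work-up; then TFA, CH2Cl2, rt
Reagents that add atoms: none
Why: LiBH4 should cleave the imide reductively without touching the tert-butyl ester or the alkene, and acid then closes the γ-lactone by intramolecular transesterification, the stereocentre being untouched.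

**Step 4**
Reactants: 8 (4R)-4-(but-3-en-1-yl)oxolan-2-one; 9 tert-butyldimethyl(prop-2-yn-1-yloxy)silane
Product: 11 (6R)-1-[(tert-butyldimethylsilyl)oxy]-6-(hydroxymethyl)dec-9-en-2-yn-4-one, via lithium acetylide 10 (not isolated)
Conditions: 9, n-BuLi, THF, −78 °C; then 8, −78 °C; aq. NH4Cl
Reagents that add atoms: none
Why: Acylation of a lithium acetylide by a γ-lactone should stop at the lithium hemiketal at −78 °C, so that the hydroxy ynone (in equilibrium with its lactol) is released only on work-up.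

**Step 5**
Reactants: 11 (6R)-1-[(tert-butyldimethylsilyl)oxy]-6-(hydroxymethyl)dec-9-en-2-yn-4-one
Product: 12 (6R)-1-[(tert-butyldimethylsilyl)oxy]-6-{[(tert-butyldiphenylsilyl)oxy]methyl}dec-9-en-2-yn-4-one
Conditions: TBDPSCl, Et3N, DMAP (cat.), CH2Cl2, 0 °C → rt
Reagents that add atoms: tert-butyl(chloro)diphenylsilane, CC(C)(C)[Si](Cl)(c1ccccc1)c1ccccc1
Why: Silyl ether formation at the primary hydroxyl should be fast and should pull the lactol/keto alcohol equilibrium to the open ynone.

**Step 6**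
Reactants: 12 (6R)-1-[(tert-butyldimethylsilyl)oxy]-6-{[(tert-butyldiphenylsilyl)oxy]methyl}dec-9-en-2-yn-4-one
Product: 13 (4R,6R)-1-[(tert-butyldimethylsilyl)oxy]-6-{[(tert-butyldiphenylsilyl)oxy]methyl}dec-9-en-2-yn-4-ol
Conditions: Ru[(R,R)-TsDPEN](p-cymene) (2 mol%), i-PrOH, rt
Reagents that add atoms: none
Why: Noyori asymmetric transfer hydrogenation of an α,β-acetylenic ketone, in which the alkynyl group takes the place of the aryl group of the usual model, so the (R,R)-catalyst should give the (4R)-carbinol (future C11a) under reagent control.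

**Step 7**
Reactants: 13 (4R,6R)-1-[(tert-butyldimethylsilyl)oxy]-6-{[(tert-butyldiphenylsilyl)oxy]methyl}dec-9-en-2-yn-4-ol
Product: 15 (2Z,4R,6R)-1-[(tert-butyldimethylsilyl)oxy]-6-{[(tert-butyldiphenylsilyl)oxy]methyl}-2-iododeca-2,9-dien-4-ol, via vinylalanate 14 (not isolated)
Conditions: NaAlH2(OCH2CH2OMe)2, THF, 0 °C; then I2, −78 → 0 °C
Reagents that add atoms: iodine, [I][I]
Why: Hydroxyl-directed trans-hydroalumination of the propargylic alcohol places aluminium on the distal alkyne carbon in a five-membered alanate, and iodinolysis with retention should give the (Z)-iodoalkene.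

**Step 8**
Reactants: 15 (2Z,4R,6R)-1-[(tert-butyldimethylsilyl)oxy]-6-{[(tert-butyldiphenylsilyl)oxy]methyl}-2-iododeca-2,9-dien-4-ol
Product: 16 (5R)-3-{[(tert-butyldimethylsilyl)oxy]methyl}-5-[(2R)-2-{[(tert-butyldiphenylsilyl)oxy]methyl}hex-5-en-1-yl]furan-2(5H)-one
Conditions: Pd(PPh3)4 (5 mol%), CO (1 atm), K2CO3, THF, 50 °C
Reagents that add atoms: carbon monoxide, [C-]#[O+]
Why: Palladium-catalysed carbonylative lactonisation (oxidative addition to zerovalent palladium, CO insertion, capture of the acylpalladium by the cis hydroxyl) should close the butenolide, and the mild carbonate base should not epimerise the γ-carbon.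

**Step 9**
Reactants: 16 (5R)-3-{[(tert-butyldimethylsilyl)oxy]methyl}-5-[(2R)-2-{[(tert-butyldiphenylsilyl)oxy]methyl}hex-5-en-1-yl]furan-2(5H)-one
Product: 18 (4R)-5-[(2R)-4-{[(tert-butyldimethylsilyl)oxy]methyl}-5-oxo-2,5-dihydrofuran-2-yl]-4-{[(tert-butyldiphenylsilyl)oxy]methyl}pentanal, via ozonide 17 (not isolated)
Conditions: O3, CH2Cl2, −78 °C; then PPh3, −78 °C → rt
Reagents that add atoms: ozone, [O-][O+]=O
Why: Ozonolysis with reductive work-up should cleave only the electron-rich terminal alkene, the butenolide alkene being deactivated by its carbonyl group.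

**Step 10**
Reactants: 19 methyl (triphenylphosphoranylidene)acetate; 20 allyl bromide
Product: 22 methyl 2-(triphenylphosphoranylidene)pent-4-enoate, via phosphonium bromide 21 (not isolated)
Conditions: CHCl3, reflux; then NaOH (aq), CH2Cl2, rt
Reagents that add atoms: none
Why: C-alkylation of a stabilised phosphorane by an allylic bromide followed by deprotonation of the salt is the usual route to α-substituted ester ylides.

**Step 11**
Reactants: 18 (4R)-5-[(2R)-4-{[(tert-butyldimethylsilyl)oxy]methyl}-5-oxo-2,5-dihydrofuran-2-yl]-4-{[(tert-butyldiphenylsilyl)oxy]methyl}pentanal; 22 methyl 2-(triphenylphosphoranylidene)pent-4-enoate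
Product: 23 methyl (2E,6R)-7-[(2R)-4-{[(tert-butyldimethylsilyl)oxy]methyl}-5-oxo-2,5-dihydrofuran-2-yl]-6-{[(tert-butyldiphenylsilyl)oxy]methyl}-2-(prop-2-en-1-yl)hept-2-enoate
Conditions: toluene, 90 °C
Reagents that add atoms: none
Why: Wittig olefination with an α-substituted stabilised ylide should give the trisubstituted enoate with the aldehyde chain trans to the ester (E), which is the geometry of the ring alkene C6=C7.

**Step 12**
Reactants: 23 methyl (2E,6R)-7-[(2R)-4-{[(tert-butyldimethylsilyl)oxy]methyl}-5-oxo-2,5-dihydrofuran-2-yl]-6-{[(tert-butyldiphenylsilyl)oxy]methyl}-2-(prop-2-en-1-yl)hept-2-enoate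
Product: 24 methyl (2E,6R)-6-{[(tert-butyldiphenylsilyl)oxy]methyl}-7-[(2R)-4-(hydroxymethyl)-5-oxo-2,5-dihydrofuran-2-yl]-2-(prop-2-en-1-yl)hept-2-enoate
Conditions: CSA (10 mol%), MeOH/CH2Cl2 (1:1), 0 °C
Reagents that add atoms: none
Why: Acid-catalysed methanolysis should remove the primary allylic TBS ether much faster than the TBDPS ether (selective desilylation).

**Step 13**
Reactants: 24 methyl (2E,6R)-6-{[(tert-butyldiphenylsilyl)oxy]methyl}-7-[(2R)-4-(hydroxymethyl)-5-oxo-2,5-dihydrofuran-2-yl]-2-(prop-2-en-1-yl)hept-2-enoate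
Product: 25 methyl (2E,6R)-7-[(2R)-4-(bromomethyl)-5-oxo-2,5-dihydrofuran-2-yl]-6-{[(tert-butyldiphenylsilyl)oxy]methyl}-2-(prop-2-en-1-yl)hept-2-enoate
Conditions: CBr4, PPh3, CH2Cl2, 0 °C
Reagents that add atoms: carbon tetrabromide, BrC(Br)(Br)Br
Why: Appel bromination converts the primary allylic alcohol into the bromide under neutral conditions that leave the alkenes, esters and silyl ether alone.

**Step 14**
Reactants: 25 methyl (2E,6R)-7-[(2R)-4-(bromomethyl)-5-oxo-2,5-dihydrofuran-2-yl]-6-{[(tert-butyldiphenylsilyl)oxy]methyl}-2-(prop-2-en-1-yl)hept-2-enoate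
Product: 27 methyl (2E,6R)-7-[(2R)-4-(bromomethyl)-5-oxo-2,5-dihydrofuran-2-yl]-6-{[(tert-butyldiphenylsilyl)oxy]methyl}-2-(2-oxoethyl)hept-2-enoate, via diol 26 (not isolated)
Conditions: OsO4 (2 mol%), NaIO4, 2,6-lutidine, dioxane/H2O (3:1), rt
Reagents that add atoms: osmium tetroxide, O=[Os](=O)(=O)=O; sodium periodate, [Na+].[O-]I(=O)(=O)=O
Why: Lemieux–Johnson cleavage (catalytic dihydroxylation, then periodate cleavage) should select the monosubstituted alkene over the two conjugated electron-poor alkenes and release the β,γ-unsaturated aldehyde under buffered, non-basic conditions.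

**Step 15**
Reactants: 27 methyl (2E,6R)-7-[(2R)-4-(bromomethyl)-5-oxo-2,5-dihydrofuran-2-yl]-6-{[(tert-butyldiphenylsilyl)oxy]methyl}-2-(2-oxoethyl)hept-2-enoate
Product: 30 methyl (3aR,4S,6E,10R,11aR)-10-{[(tert-butyldiphenylsilyl)oxy]methyl}-4-hydroxy-3-methylidene-2-oxo-2,3,3a,4,5,8,9,10,11,11a-decahydrocyclodeca[b]furan-6-carboxylate, via allylchromium dichloride 28 (not isolated), via chromium alkoxide 29 (not isolated)
Conditions: CrCl2 (8 equiv), THF, rt, slow addition of 27 (final 2 mM); then H2O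
Reagents that add atoms: none
Why: Two equivalents of CrCl2 (divalent chromium) reduce the allylic bromide to the allylchromium dichloride 28 (trivalent chromium), which adds to the aldehyde through a six-membered Zimmerman–Traxler chair with allyl transposition, so that the butenolide β-carbon becomes C3a, the ring double bond moves out to the C3 methylidene, and alkoxide 29 is hydrolysed on work-up. The closest known reaction type is the Nozaki–Hiyama–Kishi allylation of aldehydes by 3-(bromomethyl)furan-2(5H)-ones, and chromium-mediated allylation is an established way to close ten-membered and larger carbocycles. The ten-membered ring closes by 10-exo-trig attack of C3a on the aldehyde carbon C4, helped by the pre-set C6=C7 alkene whose cis ring bonds act as a turn. C3a is controlled by the existing C11a centre, since the aldehyde should approach the butenolide face opposite the C11a–C11 bond, which gives the trans ring fusion. C4 is controlled by the chair, in which the ring holds the γ-substituent (C11a) trans to the CH2Cr carbon and the aldehyde chain (C5) sits equatorial, which predicts the anti (3aR,4S) alcohol, the C4 epimer of the target oxygen pattern, accepted on purpose because step 16 inverts this centre. The step needs γ- over α-attack of the allyl unit (inherent in the cyclic transition state), intra- over intermolecular coupling (slow addition to excess CrCl2 at high dilution) and tolerance of lactone, esters and silyl ether (CrCl2 reacts only with the allylic bromide and the aldehyde).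

**Step 16**
Reactants: 30 methyl (3aR,4S,6E,10R,11aR)-10-{[(tert-butyldiphenylsilyl)oxy]methyl}-4-hydroxy-3-methylidene-2-oxo-2,3,3a,4,5,8,9,10,11,11a-decahydrocyclodeca[b]furan-6-carboxylate; 31 (2R)-2-methylbutanoic acid
Product: 32 methyl (3aS,4R,6E,10R,11aR)-10-{[(tert-butyldiphenylsilyl)oxy]methyl}-4-{[(2R)-2-methylbutanoyl]oxy}-3-methylidene-2-oxo-2,3,3a,4,5,8,9,10,11,11a-decahydrocyclodeca[b]furan-6-carboxylate
Conditions: PPh3, DIAD, toluene, 0 °C → rt
Reagents that add atoms: none
Why: Mitsunobu esterification, in which the C4 alkoxyphosphonium is displaced by the carboxylate with inversion (4S → 4R), so one operation installs the side chain and corrects C4 while the α-centre of the acid is not touched.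

**Step 17**
Reactants: 32 methyl (3aS,4R,6E,10R,11aR)-10-{[(tert-butyldiphenylsilyl)oxy]methyl}-4-{[(2R)-2-methylbutanoyl]oxy}-3-methylidene-2-oxo-2,3,3a,4,5,8,9,10,11,11a-decahydrocyclodeca[b]furan-6-carboxylate
Product: 33 methyl (3aS,4R,6E,10R,11aR)-10-(hydroxymethyl)-4-{[(2R)-2-methylbutanoyl]oxy}-3-methylidene-2-oxo-2,3,3a,4,5,8,9,10,11,11a-decahydrocyclodeca[b]furan-6-carboxylate (CNP0141952.3)
Conditions: HF·pyridine, pyridine, THF, 0 °C → rt
Reagents that add atoms: none
Why: Buffered fluoride cleavage of the primary TBDPS ether is mild enough for the α-methylene lactone and both esters and touches no stereocentre.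

**Compound list**
1 | (4S)-4-benzyl-1,3-oxazolidin-2-one | O=C1OC[C@H](Cc2ccccc2)N1 | starting material
2 | hex-5-enoyl chloride | C=CCCCC(Cl)=O | starting material
3 | (4S)-4-benzyl-3-(hex-5-enoyl)-1,3-oxazolidin-2-one | O=C1OC[C@H](Cc2ccccc2)N1C(=O)CCCC=C | intermediate
4 | tert-butyl bromoacetate | BrCC(=O)OC(C)(C)C | starting material
5 | sodium (Z)-enolate of 3 | [Na+].C=CCC/C=C(\[O-])N1[C@@H](Cc2ccccc2)COC1=O | intermediate
6 | tert-butyl (3R)-3-[(4S)-4-benzyl-2-oxo-1,3-oxazolidine-3-carbonyl]hept-6-enoate | CC(C)(C)OC(=O)C[C@H](C(=O)N1[C@@H](Cc2ccccc2)COC1=O)CCC=C | intermediate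
7 | tert-butyl (3R)-3-(hydroxymethyl)hept-6-enoate | CC(C)(C)OC(=O)C[C@H](CO)CCC=C | intermediate
8 | (4R)-4-(but-3-en-1-yl)oxolan-2-one | O=C1C[C@H](CO1)CCC=C | intermediate
9 | tert-butyldimethyl(prop-2-yn-1-yloxy)silane | C#CCO[Si](C)(C)C(C)(C)C | starting material
10 | lithium acetylide of 9 | [Li]C#CCO[Si](C)(C)C(C)(C)C | intermediate
11 | (6R)-1-[(tert-butyldimethylsilyl)oxy]-6-(hydroxymethyl)dec-9-en-2-yn-4-one | CC(C)(C)[Si](C)(C)OCC#CC(=O)C[C@H](CO)CCC=C | intermediate
12 | (6R)-1-[(tert-butyldimethylsilyl)oxy]-6-{[(tert-butyldiphenylsilyl)oxy]methyl}dec-9-en-2-yn-4-one | CC(C)(C)[Si](C)(C)OCC#CC(=O)C[C@H](CO[Si](c1ccccc1)(c1ccccc1)C(C)(C)C)CCC=C | intermediate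
13 | (4R,6R)-1-[(tert-butyldimethylsilyl)oxy]-6-{[(tert-butyldiphenylsilyl)oxy]methyl}dec-9-en-2-yn-4-ol | O[C@@H](C#CCO[Si](C)(C)C(C)(C)C)C[C@H](CO[Si](c1ccccc1)(c1ccccc1)C(C)(C)C)CCC=C | intermediate
14 | sodium alkenylalanate from 13 (five-membered O–Al–C ring, two 2-methoxyethoxy ligands on aluminium) | [Na+].COCCO[Al-]1(OCCOC)O[C@H](C[C@H](CO[Si](c2ccccc2)(c2ccccc2)C(C)(C)C)CCC=C)C=C1CO[Si](C)(C)C(C)(C)C | intermediate
15 | (2Z,4R,6R)-1-[(tert-butyldimethylsilyl)oxy]-6-{[(tert-butyldiphenylsilyl)oxy]methyl}-2-iododeca-2,9-dien-4-ol | O[C@@H](/C=C(\I)CO[Si](C)(C)C(C)(C)C)C[C@H](CO[Si](c1ccccc1)(c1ccccc1)C(C)(C)C)CCC=C | intermediate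
16 | (5R)-3-{[(tert-butyldimethylsilyl)oxy]methyl}-5-[(2R)-2-{[(tert-butyldiphenylsilyl)oxy]methyl}hex-5-en-1-yl]furan-2(5H)-one | CC(C)(C)[Si](C)(C)OCC1=C[C@@H](C[C@H](CO[Si](c2ccccc2)(c2ccccc2)C(C)(C)C)CCC=C)OC1=O | intermediate
17 | 1,2,4-trioxolane (ozonide) of the terminal alkene of 16, mixture at the new centre | CC(C)(C)[Si](C)(C)OCC1=C[C@@H](C[C@H](CO[Si](c2ccccc2)(c2ccccc2)C(C)(C)C)CCC2OCOO2)OC1=O | intermediate
18 | (4R)-5-[(2R)-4-{[(tert-butyldimethylsilyl)oxy]methyl}-5-oxo-2,5-dihydrofuran-2-yl]-4-{[(tert-butyldiphenylsilyl)oxy]methyl}pentanal | CC(C)(C)[Si](C)(C)OCC1=C[C@@H](C[C@H](CO[Si](c2ccccc2)(c2ccccc2)C(C)(C)C)CCC=O)OC1=O | intermediate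
19 | methyl (triphenylphosphoranylidene)acetate | COC(=O)C=P(c1ccccc1)(c1ccccc1)c1ccccc1 | starting material
20 | allyl bromide | C=CCBr | starting material
21 | (1-methoxy-1-oxopent-4-en-2-yl)triphenylphosphonium bromide | C=CCC(C(=O)OC)[P+](c1ccccc1)(c1ccccc1)c1ccccc1.[Br-] | intermediate
22 | methyl 2-(triphenylphosphoranylidene)pent-4-enoate | C=CCC(C(=O)OC)=P(c1ccccc1)(c1ccccc1)c1ccccc1 | intermediate
23 | methyl (2E,6R)-7-[(2R)-4-{[(tert-butyldimethylsilyl)oxy]methyl}-5-oxo-2,5-dihydrofuran-2-yl]-6-{[(tert-butyldiphenylsilyl)oxy]methyl}-2-(prop-2-en-1-yl)hept-2-enoate | CC(C)(C)[Si](C)(C)OCC1=C[C@@H](C[C@H](CO[Si](c2ccccc2)(c2ccccc2)C(C)(C)C)CC/C=C(/C(=O)OC)CC=C)OC1=O | intermediate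
24 | methyl (2E,6R)-6-{[(tert-butyldiphenylsilyl)oxy]methyl}-7-[(2R)-4-(hydroxymethyl)-5-oxo-2,5-dihydrofuran-2-yl]-2-(prop-2-en-1-yl)hept-2-enoate | OCC1=C[C@@H](C[C@H](CO[Si](c2ccccc2)(c2ccccc2)C(C)(C)C)CC/C=C(/C(=O)OC)CC=C)OC1=O | intermediate
25 | methyl (2E,6R)-7-[(2R)-4-(bromomethyl)-5-oxo-2,5-dihydrofuran-2-yl]-6-{[(tert-butyldiphenylsilyl)oxy]methyl}-2-(prop-2-en-1-yl)hept-2-enoate | BrCC1=C[C@@H](C[C@H](CO[Si](c2ccccc2)(c2ccccc2)C(C)(C)C)CC/C=C(/C(=O)OC)CC=C)OC1=O | intermediate
26 | 2-(2,3-dihydroxypropyl) analogue of 25 (diol from the terminal alkene, mixture at the new carbinol) | BrCC1=C[C@@H](C[C@H](CO[Si](c2ccccc2)(c2ccccc2)C(C)(C)C)CC/C=C(/C(=O)OC)CC(O)CO)OC1=O | intermediate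
27 | methyl (2E,6R)-7-[(2R)-4-(bromomethyl)-5-oxo-2,5-dihydrofuran-2-yl]-6-{[(tert-butyldiphenylsilyl)oxy]methyl}-2-(2-oxoethyl)hept-2-enoate | BrCC1=C[C@@H](C[C@H](CO[Si](c2ccccc2)(c2ccccc2)C(C)(C)C)CC/C=C(/C(=O)OC)CC=O)OC1=O | intermediate
28 | allylchromium dichloride from 27 (CrCl2 on the former CH2Br carbon) | Cl[Cr](Cl)CC1=C[C@@H](C[C@H](CO[Si](c2ccccc2)(c2ccccc2)C(C)(C)C)CC/C=C(/C(=O)OC)CC=O)OC1=O | intermediate
29 | chromium dichloride alkoxide of 30 (O4–CrCl2) | C=C1C(=O)O[C@@H]2C[C@H](CO[Si](c3ccccc3)(c3ccccc3)C(C)(C)C)CC/C=C(/C(=O)OC)C[C@H](O[Cr](Cl)Cl)[C@@H]12 | intermediate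
30 | methyl (3aR,4S,6E,10R,11aR)-10-{[(tert-butyldiphenylsilyl)oxy]methyl}-4-hydroxy-3-methylidene-2-oxo-2,3,3a,4,5,8,9,10,11,11a-decahydrocyclodeca[b]furan-6-carboxylate | C=C1C(=O)O[C@@H]2C[C@H](CO[Si](c3ccccc3)(c3ccccc3)C(C)(C)C)CC/C=C(/C(=O)OC)C[C@H](O)[C@@H]12 | intermediate
31 | (2R)-2-methylbutanoic acid | CC[C@@H](C)C(=O)O | starting material
32 | methyl (3aS,4R,6E,10R,11aR)-10-{[(tert-butyldiphenylsilyl)oxy]methyl}-4-{[(2R)-2-methylbutanoyl]oxy}-3-methylidene-2-oxo-2,3,3a,4,5,8,9,10,11,11a-decahydrocyclodeca[b]furan-6-carboxylate | C=C1C(=O)O[C@@H]2C[C@H](CO[Si](c3ccccc3)(c3ccccc3)C(C)(C)C)CC/C=C(/C(=O)OC)C[C@@H](OC(=O)[C@H](C)CC)[C@@H]12 | intermediate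
33 | methyl (3aS,4R,6E,10R,11aR)-10-(hydroxymethyl)-4-{[(2R)-2-methylbutanoyl]oxy}-3-methylidene-2-oxo-2,3,3a,4,5,8,9,10,11,11a-decahydrocyclodeca[b]furan-6-carboxylate | C=C1C(=O)O[C@@H]2C[C@H](CO)CC/C=C(/C(=O)OC)C[C@@H](OC(=O)[C@H](C)CC)[C@@H]12 | target

**Step count**
Total: 17 steps. Longest linear sequence: 16 steps (steps 1–9 and 11–17); step 10 prepares ylide 22 in a side branch.

**Steps most likely to fail**

Step 15. The ten-membered closure is slow, so intermolecular allylation (oligomers) and drift of the β,γ-unsaturated aldehyde into conjugation on the Lewis-acidic chromium salts may outrun it. The tether may also override the chair preference and erode face selectivity at C4. The fallback changes the bond that closes the ring: C3a–C4 is made intermolecularly and the cyclodecene is closed at C6=C7 by ring-closing metathesis, still after the lactone. It sets out from 16 and from ylide 22. Selective desilylation of 16 (CSA, MeOH) should give the hydroxymethyl butenolide F1, and Appel bromination (CBr4, PPh3) the bromomethyl butenolide F2. Separately, Wittig reaction of 22 with paraformaldehyde (THF, reflux) should give the diene ester F3, and OsO4/NaIO4 cleavage of its isolated alkene the aldehyde F4, to be used at once. Chromium allylation of F4 by F2 (CrCl2, THF, rt) should give the anti, trans-configured open-chain adduct F5 by the same stereochemical model as in step 15. Ring-closing metathesis of F5 (second-generation Hoveyda–Grubbs catalyst, toluene, 80 °C, 1 mM) should then close the ten-membered ring, which can only hold the new alkene with cis ring bonds, the E-enoate. The fallback comes back to the route at 30.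

Step 16. The activated C4 oxygen may be lost by E2 elimination toward C5, whose hydrogens are allylic and acidified by the enoate, or the hindered alcohol may be acylated with retention. The fallback replaces the substitution by an oxidation–reduction sequence and sets out from 30. Dess–Martin oxidation (NaHCO3, CH2Cl2) should give the C4 ketone F6. Corey–Bakshi–Shibata reduction ((S)-2-methyl-CBS-oxazaborolidine, catecholborane, toluene, −78 °C), with the branched C3a as the large group, should give the (4R)-alcohol F7 under reagent control. Steglich esterification of F7 with 31 (DCC, DMAP cat., CH2Cl2, 0 °C) keeps the configuration and comes back to the route at 32.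

Step 14. The conjugated alkenes may be oxidised as well, the allylic bromide may hydrolyse in the aqueous medium, and the product aldehyde may isomerise. The fallback unmasks the aldehyde from an acetal instead of cleaving an alkene next to the bromide, and sets out from 23. Lemieux–Johnson cleavage of 23, where no bromide is present, should give the silyl ether aldehyde F8. CSA with HC(OMe)3 in MeOH should form the dimethyl acetal and remove the TBS group in the same pot, giving the acetal alcohol F9. Appel bromination should give the acetal bromide F10, and mild hydrolysis (LiBF4, wet MeCN) comes back to the route at 27.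

**Further compounds**
F1 | step 15 | (5R)-5-[(2R)-2-{[(tert-butyldiphenylsilyl)oxy]methyl}hex-5-en-1-yl]-3-(hydroxymethyl)furan-2(5H)-one | OCC1=C[C@@H](C[C@H](CO[Si](c2ccccc2)(c2ccccc2)C(C)(C)C)CCC=C)OC1=O
F2 | step 15 | (5R)-3-(bromomethyl)-5-[(2R)-2-{[(tert-butyldiphenylsilyl)oxy]methyl}hex-5-en-1-yl]furan-2(5H)-one | BrCC1=C[C@@H](C[C@H](CO[Si](c2ccccc2)(c2ccccc2)C(C)(C)C)CCC=C)OC1=O
F3 | step 15 | methyl 2-methylidenepent-4-enoate | C=CCC(=C)C(=O)OC
F4 | step 15 | methyl 2-methylidene-4-oxobutanoate | C=C(CC=O)C(=O)OC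
F5 | step 15 | methyl (4S)-4-[(2R,3R)-2-[(2R)-2-{[(tert-butyldiphenylsilyl)oxy]methyl}hex-5-en-1-yl]-4-methylidene-5-oxooxolan-3-yl]-4-hydroxy-2-methylidenebutanoate | C=C1C(=O)O[C@H](C[C@H](CO[Si](c2ccccc2)(c2ccccc2)C(C)(C)C)CCC=C)[C@H]1[C@@H](O)CC(=C)C(=O)OC
F6 | step 16 | methyl (3aS,6E,10R,11aR)-10-{[(tert-butyldiphenylsilyl)oxy]methyl}-3-methylidene-2,4-dioxo-2,3,3a,4,5,8,9,10,11,11a-decahydrocyclodeca[b]furan-6-carboxylate | C=C1C(=O)O[C@@H]2C[C@H](CO[Si](c3ccccc3)(c3ccccc3)C(C)(C)C)CC/C=C(/C(=O)OC)CC(=O)[C@@H]12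
F7 | step 16 | methyl (3aR,4R,6E,10R,11aR)-10-{[(tert-butyldiphenylsilyl)oxy]methyl}-4-hydroxy-3-methylidene-2-oxo-2,3,3a,4,5,8,9,10,11,11a-decahydrocyclodeca[b]furan-6-carboxylate | C=C1C(=O)O[C@@H]2C[C@H](CO[Si](c3ccccc3)(c3ccccc3)C(C)(C)C)CC/C=C(/C(=O)OC)C[C@@H](O)[C@@H]12
F8 | step 14 | methyl (2E,6R)-7-[(2R)-4-{[(tert-butyldimethylsilyl)oxy]methyl}-5-oxo-2,5-dihydrofuran-2-yl]-6-{[(tert-butyldiphenylsilyl)oxy]methyl}-2-(2-oxoethyl)hept-2-enoate | CC(C)(C)[Si](C)(C)OCC1=C[C@@H](C[C@H](CO[Si](c2ccccc2)(c2ccccc2)C(C)(C)C)CC/C=C(/C(=O)OC)CC=O)OC1=O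
F9 | step 14 | methyl (2E,6R)-6-{[(tert-butyldiphenylsilyl)oxy]methyl}-2-(2,2-dimethoxyethyl)-7-[(2R)-4-(hydroxymethyl)-5-oxo-2,5-dihydrofuran-2-yl]hept-2-enoate | OCC1=C[C@@H](C[C@H](CO[Si](c2ccccc2)(c2ccccc2)C(C)(C)C)CC/C=C(/C(=O)OC)CC(OC)OC)OC1=O
F10 | step 14 | methyl (2E,6R)-7-[(2R)-4-(bromomethyl)-5-oxo-2,5-dihydrofuran-2-yl]-6-{[(tert-butyldiphenylsilyl)oxy]methyl}-2-(2,2-dimethoxyethyl)hept-2-enoate | BrCC1=C[C@@H](C[C@H](CO[Si](c2ccccc2)(c2ccccc2)C(C)(C)C)CC/C=C(/C(=O)OC)CC(OC)OC)OC1=O
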